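The runs are calculated on assumed constants, and the scatter is random.

The pitfall is to let the protic impurity destroy its own amount of starting material in every flask. It is in a race, so we divide two rates.

| setting | maple | ash | winter | autumn |
|---|---|---|---|---|
| starting material | 0.14 M | 0.56 M | 0.20 M | 0.80 M |
| protic impurity | 0.040 M | 0.040 M | 0.0400 M | 0.0400 M |
| remark | run made earlier | run made earlier |  |  |
| time |  |  | 5.0 h | 3.0 h |

| maple: time / min | maple: target / % | ash: time / min | ash: target / % |
|---|---|---|---|
| 25.0 | 3.2 | 25.0 | 1.7 |
| 50.0 | 9.8 | 50.0 | 10.3 |
| 60.0 | 11.1 | 60.0 | 11.7 |
| 90.0 | 15.6 | 90.0 | 17.9 |

(readings scatter by 1 percentage point)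

* the winner by amount of target, in percent of the starting material charged; "neither" if no more than 2 percentage points parts them (winter / autumn / neither)
* how much target is there at the end, in percent of the starting material charged: winter
* how much target is there at the end, in percent of the starting material charged: autumn

- the numbers in the tables scatter by 1 percentage point (one standard deviation)

Maple and ash nearly coincide in percent, so we take the main loss as first order, and the quench as impurity times starting material. Their quotient is impurity over a constant c, and time drops out. Let e be the impurity charge as a fraction of the starting material charge, h the fraction of impurity left, and a the constant c over that charge. At full conversion the shares sum: e(1−h) − a·ln h = 1.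

We take ash as losing e = 0.0714. Readings from 50.0 min on, summed, give maple over ash as 0.915. So maple loses 0.151, not 0.286, and keeps h = 0.473. The balance gives c = 0.159 M, the break-even impurity level: at this level quench and main loss run equally fast. It is an inverse selectivity factor. With this scatter it is a rough reading.

In winter, h of a third makes the balance 1.01, so the quenched share is 0.133. In autumn nearly all the impurity goes, a share of 0.0500. By our reckoning autumn keeps more of its charge unquenched, by a factor of 1.10, but winter runs longer, by a factor of 1.67, so we pick winter.

The forecast says winter, with 46% for winter and 38% for autumn, from “the impurity destroying starting material one-for-one”. Its winter share is thus 0.200, ours 0.133.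

Winter gives 33.5% and autumn 29.0%, so winter leads.

    starting material ⇌ intermediate A (K = 1.90, k = 0.390 h⁻¹)
    starting material → intermediate B (k = 1.70 h⁻¹)
    starting material → side product A (k = 1.30 h⁻¹)
    intermediate B → target (k = 0.400 h⁻¹)
    intermediate B ⇌ intermediate C (K = 13.0, k = 0.0980 h⁻¹)
    starting material + protic impurity → quenched substrate (k = 19.0 M⁻¹ h⁻¹)
    starting material + intermediate A → side product B (k = 0.0800 M⁻¹ h⁻¹)

Quenched substrate holds 13.0% of winter's charge at 5.00 h. With winter's simulated 35.2% of impurity left, the balance with 0.159 M comes to 0.960, where winter's conversion of 99.8% asks for about 1.

Now take winter with 0.16 M of impurity. There, h of half makes the balance 0.951, so h lies a little lower and the share a little above 0.400. The computed flask keeps 49.0% of its impurity, with 40.8% quenched and 23.0% target.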